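(The runs were generated by integration with made-up constants; scatter was added.)

If the run is repeated, the reading to watch is the fraction of starting complex left: charged at 20 mM against 60.0 mM of incoming ligand, it is the limiting reagent.

| flask | starting complex | incoming ligand | leaving ligand | remark | time |
|---|---|---|---|---|---|
| violet | 20 mM | 60 mM | 140 mM | run made earlier |  |
| grey | 20 mM | 60 mM | 220 mM | run made earlier |  |
| flask | 20 mM | 60.0 mM | 100 mM |  | 15 h |

| run | time / h | complex with one exchanged / % | starting complex / % |
|---|---|---|---|
| violet | 2.50 | 8.5 | 91.3 |
| violet | 6.00 | 18.2 | 80.8 |
| violet | 12.0 | 26.0 | 64.9 |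
| violet | 20.0 | 32.0 | 50.4 |
| grey | 2.50 | 8.2 | 91.1 |
| grey | 6.00 | 17.6 | 80.1 |
| grey | 12.0 | 27.0 | 65.6 |
| grey | 20.0 | 33.1 | 50.6 |

(standard deviation of a reading: 0.5 percentage points)

- equivalents of incoming ligand to starting complex, everything else as given, that leave most complex with one exchanged at 15 h
- the amount of complex with one exchanged then, in percent of the starting complex charged
- the amount of complex with one exchanged with the amounts as given



The violet and grey runs differ by less than the scatter in that fraction (50.4% and 50.6% at 20.0 h), so leaving ligand is taken as idle, also at the flask's lower charge, and the two runs are averaged. Exposure, minus the logarithm of the fraction left, is then 0.683. For two first-order steps in a row, the mean 32.5% of complex with one exchanged gives a selectivity factor, its loss constant over its making constant, of 1.17. So at 15 h exposure is 0.512 and complex with one exchanged 29.4%; its peak, 34.0%, lies at exposure 0.925.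

But a single charge of incoming ligand was tried, so first order in it is assumed. Each starting complex lost takes one equivalent and each complex gone further is taken to need one more, so the mean level is the charge minus half of that use. Exposure per hour and mean equivalent is 0.0128 h⁻¹. The peak at 15 h therefore needs 5.25 equivalents.

The forecast, reasoning that "Starting complex decays in two consecutive steps", gives 29.3%, and 33.5% at 5.2 equiv. The flask gives 30.0%, and 34.3% at 5.29 equiv.

    starting complex + incoming ligand → leaving ligand + complex with one exchanged (k = 1.80 × 10⁻⁴ L mol⁻¹ s⁻¹)
    complex with one exchanged + incoming ligand → leaving ligand + complex with two exchanged (k = 6.60 × 10⁻⁵ L mol⁻¹ s⁻¹)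
    complex with two exchanged + incoming ligand → leaving ligand + complex with three exchanged (k = 4.00 × 10⁻⁴ L mol⁻¹ s⁻¹)
    complex with one exchanged + incoming ligand → over-reaction product (k = 1.40 × 10⁻⁴ L mol⁻¹ s⁻¹)

The flask's 58.9% of starting complex is an exposure of 0.529, short of the peak's 0.925. At 15.0 h its complex with one exchanged is made 1.72 times faster than used up, each step taken net, down from 3.86 at 6.16 h.

For the neighbour charged with 150 mM of incoming ligand and read at 15 h, 0.0128 h⁻¹ with the use at the peak as a first guess gives exposure 1.36. The neighbour's own use at that exposure, by the same rule, brings it to 1.33, past the peak, hence 26.4% of starting complex and 31.5% of complex with one exchanged. That neighbour holds 26.5% and 32.0%.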